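The electrophile in the north flask is what you follow here; south, its nearest neighbour, differs from it in the free base.

| flask | electrophile | free base | protonated nucleophile | remark | time |
|---|---|---|---|---|---|
| north | 0.20 mM | 2 equiv | 1.2 equiv | the very flask that is asked about, followed so far |  |
| south | 0.20 mM | 1.3 equiv | 1.2 equiv | run made earlier |  |
| flask | 0.20 mM | 2.00 equiv | 1.20 equiv |  | 2.0 min |

| run | time / s | electrophile / % | product / % |
|---|---|---|---|
| north | 10.0 | 73.5 | 27.3 |
| north | 20.0 | 54.1 | 46.2 |
| north | 40.0 | 29.7 | 70.6 |
| south | 10.0 | 76.5 | 23.4 |
| south | 15.0 | 66.9 | 32.9 |
| south | 25.0 | 52.3 | 48.1 |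
| south | 50.0 | 28.3 | 73.0 |

(scatter of a reading: 0.5 percentage points)

1. part of the electrophile that has reacted at 2.0 min
2. share of the unused nucleophile that is free and not bound as protonated nucleophile, at 2.0 min

- the numbers in the tables scatter with a standard deviation of 0.5 percentage points
- the earlier runs do not show how much of nucleophile is bound; that part of a forecast is a guess

Assume each product costs one nucleophile. Then the ceiling C is the nucleophile charged as a percentage of the electrophile charged: 120%. It stands above complete reaction, so in north and south the electrophile is the limiting reagent.

The late loss of electrophile gives a read constant k of 0.0300 s⁻¹ in north and 0.0246 s⁻¹ in south. North runs faster, by a factor of 1.22 for a factor of 1.54 in free base. Both runs share the same C, so the free base moves their clock and leaves their ceiling alone.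

Your reckoning for a flask is the lesser of C and the clock, one minus exp(−kt). For north at 2.0 min the clock gives 97.3%, below C, so you commit to that. The readings do not show how the unused nucleophile divides, so its free share stays a guess.

The forecast gave 96% (92% to 98.5%) reacted, less than your clock, and 60% (25% to 90%) free, with this among its grounds: “a bound reservoir keeps releasing free nucleophile”.

The north flask gives 97.9% reacted and 44.0% free.

    acid set free + free base ⇌ salt of the base (K = 2.65 × 10⁷ M⁻¹, k = 3650 M⁻¹ s⁻¹)
    electrophile + nucleophile → acid set free + product (k = 2160 M⁻¹ s⁻¹)
    nucleophile + acid set free ⇌ protonated nucleophile, settled at all times (K = 2.00 × 10⁶ M⁻¹)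
    acid set free → by-product carried off (k = 0.402 s⁻¹)

In the north flask the half-life of nucleophile by its step with the electrophile at 0.315 min is 2.9 s, shorter than the 2.0 min of the run. Against C, the result in the north flask leaves 22 percentage points of unused nucleophile, free and bound together, counted on the electrophile charged.

A neighbour of the north flask, charged with 0.480 equiv of protonated nucleophile and otherwise the same, has C = 48.0%, below the north clock, so the reckoning gives C. Computed, this neighbour has 48.0% reacted at 2.0 min and keeps 52.0% of its electrophile, with 4.87 × 10⁻⁹ mM of nucleophile left.

(The runs are calculated with constants of no real substance, noise included.)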